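**Plan**
Ring numbering: C1 (CO2Me), C2 (OH), C3 (prenyl), C4 (OH), C5 (prenyl), C6 (2-phenylethyl). The enabling feature is prenylated C3 flanked by the oxygenated C2 and C4, the imprint of an O-substituted alkyne (C2–C3) bonded to a ketene carbonyl (C4).
Retrosynthesis: free the C2 hydroxyl from a silyl ether, then cut C1–C6, C1–C2, C3–C4 and C4–C5 together, giving diazo keto ester 10 (C1, C4, C5, C6) and siloxyalkyne 15 (C2, C3).
Compound 10 is cut at its enone C=C (ring bond C5–C6) into diazo keto ester 4 and aldehyde 6; 4 comes from 4-phenylbutanoic acid by two-carbon homologation and diazo transfer.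
Compound 15 comes from 4-methylpent-3-enoic acid through its methyl ester, an ynolate rearrangement that adds one carbon and keeps the prenyl group, and O-silylation.
Forward: the two branches meet in step 8, where the only ring (the benzene ring) is formed; desilylation ends the route.
Stereochemistry: the target has no stereocenter; the only stereo element on the way is the 4E alkene of 10, set by elimination and consumed in the ring closure.

Key step: step 8

Assumption: 4-methylpent-3-enoic acid 11 is bought (otherwise one oxidation from alcohol 5); 8, 17 and 19 are racemic, since none of their stereocenters reaches the target.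

**Step 1**
Reactants: 1 4-phenylbutanoic acid
Product: 3 methyl 3-oxo-6-phenylhexanoate, via acyl imidazolide 2 (not isolated)
Conditions: CDI, THF, rt; then MeO2CCH2CO2K, MgCl2, THF, rt to 50 °C; aq. HCl work-up
Reagents that add atoms: potassium methyl malonate, COC(=O)CC(=O)[O-].[K+]
Why: Masamune–Brooks homologation, in which acyl imidazolide 2 C-acylates the magnesium chelate of the malonate half-ester and the adduct loses CO2 on acidic work-up, the standard two-carbon extension of an acid to a β-keto ester.

**Step 2**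
Reactants: 3 methyl 3-oxo-6-phenylhexanoate
Product: 4 methyl 2-diazo-3-oxo-6-phenylhexanoate
Conditions: 4-acetamidobenzenesulfonyl azide, Et3N, MeCN, 0 °C to rt
Reagents that add atoms: 4-acetamidobenzenesulfonyl azide, CC(=O)Nc1ccc(cc1)S(=O)(=O)N=[N+]=[N-]
Why: Regitz diazo transfer, in which the amine-generated enolate of the 1,3-dicarbonyl attacks the terminal azide nitrogen and expels the sulfonamide, routine for β-keto esters and harmless to the rest of 3.

**Step 3**
Reactants: 5 4-methylpent-3-en-1-ol
Product: 6 4-methylpent-3-enal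
Conditions: Dess–Martin periodinane, pyridine, CH2Cl2, 0 °C to rt; used at once as a CH2Cl2 solution
Reagents that add atoms: none
Why: Dess–Martin oxidation stops at the aldehyde under near-neutral buffered conditions that should keep the β,γ-alkene out of conjugation, and the volatile product is carried on without concentration.

**Step 4**
Reactants: 4 methyl 2-diazo-3-oxo-6-phenylhexanoate; 6 4-methylpent-3-enal
Product: 8 methyl 2-diazo-5-hydroxy-8-methyl-3-oxo-4-(2-phenylethyl)non-7-enoate, via titanium enolate 7 (not isolated)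
Conditions: TiCl4, Et3N, CH2Cl2, −78 °C; then 6, −78 °C
Reagents that add atoms: none
Why: Titanium enolate aldol addition, a known reaction of α-diazo-β-keto esters, in which TiCl4/Et3N can enolize 4 only at C4 and the weakly basic Z-enolate 7 adds to the enolizable aldehyde through a closed chair transition state that should favor the syn aldol, the configuration of the two new stereocenters (racemic diastereomer mixture) being irrelevant because step 5 erases both.

**Step 5**
Reactants: 8 methyl 2-diazo-5-hydroxy-8-methyl-3-oxo-4-(2-phenylethyl)non-7-enoate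
Product: 10 methyl (4E)-2-diazo-8-methyl-3-oxo-4-(2-phenylethyl)nona-4,7-dienoate, via mesylate 9 (not isolated)
Conditions: MsCl, Et3N, CH2Cl2, 0 °C; then DBU, 0 °C
Reagents that add atoms: none
Why: Mesylation and E1cB elimination through the ketone enolate place the new alkene in conjugation with the ketone, the thermodynamic preference for the acyl group trans to the β-substituent should set the 4E geometry, and the acceptor-stabilized diazo group tolerates MsCl and amine bases at 0 °C.

**Step 6**
Reactants: 11 4-methylpent-3-enoic acid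
Product: 12 methyl 4-methylpent-3-enoate
Conditions: MeI, K2CO3, DMF, rt
Reagents that add atoms: iodomethane, CI
Why: SN2 O-alkylation of the carboxylate under mild carbonate base avoids the acid-promoted lactonization onto the trisubstituted alkene that a Fischer esterification would risk.

**Step 7**
Reactants: 12 methyl 4-methylpent-3-enoate
Product: 15 (5-methylhex-4-en-1-ynoxy)tri(propan-2-yl)silane, via dibromo enolate 13 (not isolated), via lithium ynolate 14 (not isolated)
Conditions: CH2Br2, lithium 2,2,6,6-tetramethylpiperidide, THF, −78 °C; then 12; LiN(SiMe3)2; n-BuLi, −78 to 0 °C; then iPr3SiCl, −78 °C to rt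
Reagents that add atoms: dibromomethane, BrCBr; chlorotri(propan-2-yl)silane, CC(C)[Si](Cl)(C(C)C)C(C)C
Why: Kowalski ynolate chemistry, in which LiCHBr2 adds to the ester, dibromo enolate 13 undergoes bromine–lithium exchange and a carbenoid 1,2-shift of the prenyl group to ynolate 14 (one carbon gained, prenyl retained), and the bulky chlorosilane silylates 14 on oxygen as is known for triisopropylsilyl chloride.

**Step 8**
Reactants: 10 methyl (4E)-2-diazo-8-methyl-3-oxo-4-(2-phenylethyl)nona-4,7-dienoate; 15 (5-methylhex-4-en-1-ynoxy)tri(propan-2-yl)silane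
Product: 20 methyl 4-hydroxy-3,5-bis(3-methylbut-2-enyl)-6-(2-phenylethyl)-2-[tri(propan-2-yl)silyloxy]benzoate, via vinylketene 16 (not isolated), via cyclobutenone 17 (not isolated), via dienylketene 18 (not isolated), via cyclohexadienone 19 (not isolated)
Conditions: hν (254 nm, low-pressure Hg lamp, Vycor), excess 15, degassed ClCH2CH2Cl, rt; then 80 °C
Reagents that add atoms: none
Why: Proposed new method: light expels N2 from 10 and the alkenyl group shifts from the ketone carbon to the diazo carbon (Wolff rearrangement, bond C1–C6) to give the ester-bearing vinylketene 16, whose ketene carbon is attacked by the nucleophilic prenyl-bearing carbon of 15 while the silyloxy carbon closes onto the ester-bearing carbon, a (2+2) cycloaddition (C3–C4 and C1–C2) that gives 4-alkenylcyclobutenone 17. Four-electron electrocyclic opening of 17 leads to dienylketene 18, and the only ring of the target is then closed by a thermal disrotatory six-electron electrocyclization (C4–C5) to dienone 19, which tautomerizes to phenol 20. The closest known reaction type is the photochemical Wolff variant of the Danheiser benzannulation, in which α,β-unsaturated α-diazo ketones with hydrogen on the diazo carbon combine with triisopropylsiloxyalkynes to give resorcinol monosilyl ethers; the ester on the diazo carbon is the untested element. No stereocenter survives, since the quaternary carbon of racemic 17 and the sp3 carbon of racemic 19 both end as aromatic carbons. The step needs migration of the alkenyl group and not of methoxy (ketone substituents migrate in preference to alkoxy in 2-diazo-3-oxo esters), (2+2) addition across the ketene C=C and not hetero-(4+2) addition through the ester carbonyl (the polarized alkyne carbon bonds first to the ketene carbon and the enolate is expected to close through carbon as in known ketene–ynol ether additions), and inward rotation of the alkenyl group on ring opening, which is helped by the reversibility of that opening against the irreversible aromatization. The 4E geometry of 10 keeps hydrogen on the inside of the triene terminus and holds the side-chain alkene away from the ketene.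

**Step 9**
Reactants: 20 methyl 4-hydroxy-3,5-bis(3-methylbut-2-enyl)-6-(2-phenylethyl)-2-[tri(propan-2-yl)silyloxy]benzoate
Product: 21 methyl 2,4-dihydroxy-3,5-bis(3-methylbut-2-enyl)-6-(2-phenylethyl)benzoate
Conditions: Bu4NF, AcOH, THF, 0 °C
Reagents that add atoms: none
Why: Fluoride-induced cleavage of the aryl silyl ether, with acetic acid buffering the phenoxide so that the methyl ester and the prenyl groups next to the phenols are left alone.

**Compound list**
1 | 4-phenylbutanoic acid | OC(=O)CCCc1ccccc1 | starting material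
2 | 1-(1H-imidazol-1-yl)-4-phenylbutan-1-one | O=C(CCCc1ccccc1)n1ccnc1 | intermediate
3 | methyl 3-oxo-6-phenylhexanoate | COC(=O)CC(=O)CCCc1ccccc1 | intermediate
4 | methyl 2-diazo-3-oxo-6-phenylhexanoate | COC(=O)C(=[N+]=[N-])C(=O)CCCc1ccccc1 | intermediate
5 | 4-methylpent-3-en-1-ol | CC(C)=CCCO | starting material
6 | 4-methylpent-3-enal | CC(C)=CCC=O | intermediate
7 | methyl (3Z)-2-diazo-6-phenyl-3-[(trichlorotitanio)oxy]hex-3-enoate | COC(=O)C(=[N+]=[N-])/C(O[Ti](Cl)(Cl)Cl)=C/CCc1ccccc1 | intermediate
8 | methyl 2-diazo-5-hydroxy-8-methyl-3-oxo-4-(2-phenylethyl)non-7-enoate (racemic diastereomer mixture, syn expected to predominate) | COC(=O)C(=[N+]=[N-])C(=O)C(CCc1ccccc1)C(O)CC=C(C)C | intermediate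
9 | methyl 2-diazo-5-(methanesulfonyloxy)-8-methyl-3-oxo-4-(2-phenylethyl)non-7-enoate (racemic diastereomer mixture) | COC(=O)C(=[N+]=[N-])C(=O)C(CCc1ccccc1)C(OS(C)(=O)=O)CC=C(C)C | intermediate
10 | methyl (4E)-2-diazo-8-methyl-3-oxo-4-(2-phenylethyl)nona-4,7-dienoate | COC(=O)C(=[N+]=[N-])C(=O)/C(CCc1ccccc1)=C/CC=C(C)C | intermediate
11 | 4-methylpent-3-enoic acid | OC(=O)CC=C(C)C | starting material
12 | methyl 4-methylpent-3-enoate | COC(=O)CC=C(C)C | intermediate
13 | lithium 1,1-dibromo-5-methylhexa-1,4-dien-2-olate | [Li]OC(CC=C(C)C)=C(Br)Br | intermediate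
14 | lithium 5-methylhex-4-en-1-yn-1-olate | [Li]OC#CCC=C(C)C | intermediate
15 | (5-methylhex-4-en-1-ynoxy)tri(propan-2-yl)silane | CC(C)=CCC#CO[Si](C(C)C)(C(C)C)C(C)C | intermediate
16 | methyl (3E)-7-methyl-2-(oxomethylidene)-3-(2-phenylethyl)octa-3,6-dienoate | COC(=O)C(=C=O)/C(CCc1ccccc1)=C/CC=C(C)C | intermediate
17 | methyl 1-[(3E)-7-methyl-1-phenylocta-3,6-dien-3-yl]-3-(3-methylbut-2-enyl)-4-oxo-2-[tri(propan-2-yl)silyloxy]cyclobut-2-ene-1-carboxylate (racemic) | COC(=O)C1(C(=O)C(CC=C(C)C)=C1O[Si](C(C)C)(C(C)C)C(C)C)/C(CCc1ccccc1)=C/CC=C(C)C | intermediate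
18 | methyl (2Z)-7-methyl-2-[(3E)-7-methyl-1-phenylocta-3,6-dien-3-yl]-4-(oxomethylidene)-3-[tri(propan-2-yl)silyloxy]octa-2,6-dienoate | O=C=C(CC=C(C)C)/C(O[Si](C(C)C)(C(C)C)C(C)C)=C(C(=O)OC)\C(CCc1ccccc1)=C\CC=C(C)C | intermediate
19 | methyl 3,5-bis(3-methylbut-2-enyl)-4-oxo-2-(2-phenylethyl)-6-[tri(propan-2-yl)silyloxy]cyclohexa-1,5-diene-1-carboxylate (racemic) | COC(=O)C1=C(CCc2ccccc2)C(CC=C(C)C)C(=O)C(CC=C(C)C)=C1O[Si](C(C)C)(C(C)C)C(C)C | intermediate
20 | methyl 4-hydroxy-3,5-bis(3-methylbut-2-enyl)-6-(2-phenylethyl)-2-[tri(propan-2-yl)silyloxy]benzoate | COC(=O)c1c(O[Si](C(C)C)(C(C)C)C(C)C)c(CC=C(C)C)c(O)c(CC=C(C)C)c1CCc1ccccc1 | intermediate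
21 | methyl 2,4-dihydroxy-3,5-bis(3-methylbut-2-enyl)-6-(2-phenylethyl)benzoate | COC(=O)c1c(O)c(CC=C(C)C)c(O)c(CC=C(C)C)c1CCc1ccccc1 | target

**Totals**
Total step count: 9.
Longest linear sequence: 6 steps (steps 1, 2, 4, 5, 8, 9 from 4-phenylbutanoic acid); the aldehyde branch adds 1 step and the alkyne branch 2 steps.

**Steps most likely to fail**

Step 8 (proposed method). The ester-substituted ketene may be trapped through its ester carbonyl, either by hetero-(4+2) addition to the alkyne or by oxa-six-electron closure after ring opening with the ester turned inward. Methoxy may also migrate in the Wolff step. In each case no benzene ring would form. The fallback uses the benzannulation in its established form, with hydrogen on the diazo carbon, and adds the ester afterwards. It sets out from acid 1 (with 6 and 15) and returns to the route at target 21. CDI and MeNHOMe·HCl convert 1 into N-methoxy-N-methyl-4-phenylbutanamide F1. Its lithium enolate (LiN(iPr)2, THF, −78 °C) adds to aldehyde 6 to give 3-hydroxy-N-methoxy-N,6-dimethyl-2-(2-phenylethyl)hept-5-enamide F2. This is converted with MsCl/Et3N into 3-(methanesulfonyloxy)-N-methoxy-N,6-dimethyl-2-(2-phenylethyl)hept-5-enamide F3 and eliminated with DBU to (2E)-N-methoxy-N,6-dimethyl-2-(2-phenylethyl)hepta-2,5-dienamide F4. MeMgBr in THF at 0 °C gives (3E)-7-methyl-3-(2-phenylethyl)octa-3,6-dien-2-one F5. LiN(SiMe3)2 and CF3CO2CH2CF3 give (5E)-1,1,1-trifluoro-9-methyl-5-(2-phenylethyl)deca-5,8-diene-2,4-dione F6, and detrifluoroacetylative diazo transfer (MsN3, Et3N, H2O, MeCN) gives (3E)-1-diazo-7-methyl-3-(2-phenylethyl)octa-3,6-dien-2-one F7. Irradiation of F7 with 15 under the conditions of step 8 should give 2,6-bis(3-methylbut-2-enyl)-5-(2-phenylethyl)-3-[tri(propan-2-yl)silyloxy]phenol F8. Bu4NF/AcOH frees 2,4-bis(3-methylbut-2-enyl)-5-(2-phenylethyl)benzene-1,3-diol F9. Ortho-carboxylation at the only free ring position with MeOMgOCO2Me in DMF at 120 °C, followed by acidification, gives 2,4-dihydroxy-3,5-bis(3-methylbut-2-enyl)-6-(2-phenylethyl)benzoic acid F10, and Me3SiCHN2 in MeOH/toluene at 0 °C esterifies the acid to 21.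

Step 7. LiCHBr2 or the amide bases may deprotonate the doubly activated CH2 of 12 in competition with addition, with drift of the alkene into conjugation, or the ynolate may be silylated on carbon. The fallback makes the ynolate by oxidation of an acetylide and avoids the ester altogether. It sets out from aldehyde 6 and returns at ynolate 14, which is silylated to 15 as in step 7 (iPr3SiOTf or iPr3SiCl). Corey–Fuchs olefination of 6 (CBr4, PPh3, CH2Cl2, 0 °C) gives 1,1-dibromo-5-methylhexa-1,4-diene F11. Two equivalents of n-BuLi in THF at −78 °C convert it into lithium 5-methylhex-4-en-1-yn-1-ide F12, and t-BuOOLi (−78 to 0 °C) oxidizes the acetylide to 14.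

Step 5. DBU may move the 1,4-diene into conjugation with the enone, or the elimination may give incomplete E selectivity. The fallback fixes the trisubstituted alkene by a neutral olefination and installs the diazo group last. It sets out from aldehyde 6 and returns at 10. Purchased ethyl 2-bromo-4-phenylbutanoate and PPh3 give (1-ethoxy-1-oxo-4-phenylbutan-2-yl)triphenylphosphanium bromide F13, and aqueous NaOH gives the stabilized ylide ethyl 4-phenyl-2-(triphenyl-λ5-phosphanylidene)butanoate F14. Wittig reaction with 6 (CH2Cl2, rt) should give ethyl (2E)-6-methyl-2-(2-phenylethyl)hepta-2,5-dienoate F15. LiOH (THF/H2O) gives (2E)-6-methyl-2-(2-phenylethyl)hepta-2,5-dienoic acid F16. CDI gives (2E)-1-(1H-imidazol-1-yl)-6-methyl-2-(2-phenylethyl)hepta-2,5-dien-1-one F17, and MeO2CCH2CO2K/MgCl2 as in step 1 gives methyl (4E)-8-methyl-3-oxo-4-(2-phenylethyl)nona-4,7-dienoate F18. Diazo transfer as in step 2 gives 10.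

**Further compounds**
F1 | step 8 | N-methoxy-N-methyl-4-phenylbutanamide | CON(C)C(=O)CCCc1ccccc1
F2 | step 8 | 3-hydroxy-N-methoxy-N,6-dimethyl-2-(2-phenylethyl)hept-5-enamide | CON(C)C(=O)C(CCc1ccccc1)C(O)CC=C(C)C
F3 | step 8 | 3-(methanesulfonyloxy)-N-methoxy-N,6-dimethyl-2-(2-phenylethyl)hept-5-enamide | CON(C)C(=O)C(CCc1ccccc1)C(OS(C)(=O)=O)CC=C(C)C
F4 | step 8 | (2E)-N-methoxy-N,6-dimethyl-2-(2-phenylethyl)hepta-2,5-dienamide | CON(C)C(=O)/C(CCc1ccccc1)=C/CC=C(C)C
F5 | step 8 | (3E)-7-methyl-3-(2-phenylethyl)octa-3,6-dien-2-one | CC(=O)/C(CCc1ccccc1)=C/CC=C(C)C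
F6 | step 8 | (5E)-1,1,1-trifluoro-9-methyl-5-(2-phenylethyl)deca-5,8-diene-2,4-dione | FC(F)(F)C(=O)CC(=O)/C(CCc1ccccc1)=C/CC=C(C)C
F7 | step 8 | (3E)-1-diazo-7-methyl-3-(2-phenylethyl)octa-3,6-dien-2-one | [N-]=[N+]=CC(=O)/C(CCc1ccccc1)=C/CC=C(C)C
F8 | step 8 | 2,6-bis(3-methylbut-2-enyl)-5-(2-phenylethyl)-3-[tri(propan-2-yl)silyloxy]phenol | Oc1c(CC=C(C)C)c(O[Si](C(C)C)(C(C)C)C(C)C)cc(CCc2ccccc2)c1CC=C(C)C
F9 | step 8 | 2,4-bis(3-methylbut-2-enyl)-5-(2-phenylethyl)benzene-1,3-diol | Oc1cc(CCc2ccccc2)c(CC=C(C)C)c(O)c1CC=C(C)C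
F10 | step 8 | 2,4-dihydroxy-3,5-bis(3-methylbut-2-enyl)-6-(2-phenylethyl)benzoic acid | OC(=O)c1c(O)c(CC=C(C)C)c(O)c(CC=C(C)C)c1CCc1ccccc1
F11 | step 7 | 1,1-dibromo-5-methylhexa-1,4-diene | BrC(Br)=CCC=C(C)C
F12 | step 7 | lithium 5-methylhex-4-en-1-yn-1-ide | [Li]C#CCC=C(C)C
F13 | step 5 | (1-ethoxy-1-oxo-4-phenylbutan-2-yl)triphenylphosphanium bromide | CCOC(=O)C(CCc1ccccc1)[P+](c1ccccc1)(c1ccccc1)c1ccccc1.[Br-]
F14 | step 5 | ethyl 4-phenyl-2-(triphenyl-λ5-phosphanylidene)butanoate | CCOC(=O)C(CCc1ccccc1)=P(c1ccccc1)(c1ccccc1)c1ccccc1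
F15 | step 5 | ethyl (2E)-6-methyl-2-(2-phenylethyl)hepta-2,5-dienoate | CCOC(=O)/C(CCc1ccccc1)=C/CC=C(C)C
F16 | step 5 | (2E)-6-methyl-2-(2-phenylethyl)hepta-2,5-dienoic acid | OC(=O)/C(CCc1ccccc1)=C/CC=C(C)C
F17 | step 5 | (2E)-1-(1H-imidazol-1-yl)-6-methyl-2-(2-phenylethyl)hepta-2,5-dien-1-one | O=C(/C(CCc1ccccc1)=C/CC=C(C)C)n1ccnc1
F18 | step 5 | methyl (4E)-8-methyl-3-oxo-4-(2-phenylethyl)nona-4,7-dienoate | COC(=O)CC(=O)/C(CCc1ccccc1)=C/CC=C(C)C
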